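The meeting opened on the question of how much target the west flask holds at 40 min, and which of the moves open at that time pays.

| setting | west | south-west | flask |
|---|---|---|---|
| solid substrate | 0.050 M | 0.050 M | 0.050 M |
| free enzyme | 0.01 mol% | 0.01 mol% | 0.01 mol% |
| impurity | 6.3 µM | 6.3 µM | 6.3 µM |
| temperature | 37 °C | 43 °C | 37 °C |
| remark | the very flask that is asked about, followed so far | run made earlier |  |
| time |  |  | 40 min |

| run | time / min | target / % | solid substrate / % |
|---|---|---|---|
| west | 2.00 | 4.5 | 95.9 |
| west | 4.00 | 8.6 | 89.9 |
| west | 10.0 | 21.1 | 76.9 |
| west | 25.0 | 27.4 | 52.8 |
| south-west | 2.00 | 4.4 | 95.7 |
| south-west | 4.00 | 9.5 | 90.6 |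
| south-west | 10.0 | 20.1 | 77.4 |
| south-west | 25.0 | 24.5 | 54.3 |

(standard deviation of a reading: 0.5 percentage points)

- Tuesday's: at 40 min take out 90% of the target then present, then wait 40 min
- Monday's: at 40 min add free enzyme, 100% of the amount charged, then wait 40 min
- Thursday's: at 40 min raise the temperature by 20 K, then wait 40 min
- Wednesday's: change nothing and wait 40 min more

- solid substrate is a solid; its amount is given per volume of the solution
- target that was removed still counts
- at the start none of the solid substrate is in solution
- additions bring no volume worth counting

- target, in percent of the solid substrate first charged, at 40 min
- what to do for the largest gain in target; "none" if nothing gains more than 2 percentage points (Tuesday's / Monday's / Thursday's / Wednesday's / none)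
- target present, with what was taken out counted in, in percent of the solid substrate first charged, after Tuesday's
- target present, with what was taken out counted in, in percent of the solid substrate first charged, after Monday's

The analyst reported that the west run at first finds nearly as much target as solid has been lost, and later does not: the gap between solid lost and target found reads 2 percentage points at 10.0 min and 20 points at 25.0 min, ten times as much.

The chemist argued from this that the free enzyme has stopped working. She pointed to the charges: c(free enzyme) is 5.00 µM against c(impurity) 6.3 µM. So, if one enzyme takes one impurity, the impurity outnumbers the free enzyme, with 1.30 µM of impurity to spare.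

She proposed to carry one number, the turnover budget, which is target made per free enzyme charged, here 2740 from the last west reading. In powers of ten, −0.562 for the share less −4.00 for the loading gives 3.44.

The engineer objected that target was still rising between the last two west readings. The minutes keep that doubt. They commit to about 27.4% at 40 min, and expect nothing from Tuesday's. Nor do they expect anything from Thursday's, since the warmer south-west run reads 24.5% at the same time, less than the west run. For Monday's, the fresh 5.00 µM exceeds the 1.30 µM of impurity, so on that count 3.70 µM escapes poisoning. The budget does not cap that enzyme, so the meeting chose Monday's and named no figure for it.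

The forecast gave 27.8% (26.8% to 30%), a little above the minutes, chose Monday's, and put 28% after Tuesday's and 85% after Monday's, in the words “The enzyme is therefore dead.”

The flask gives 26.9% at 40 min, 26.9% after Tuesday's and 100% after Monday's, with free enzyme at 0% of its charge and impurity at 21% of its own charge, which is 1.32 µM.

    free enzyme + impurity → spent catalyst (k = 5100 /M/s, Ea = 14.0 kJ/mol)
    starting material + free enzyme → target + free enzyme, rate k2*[starting material]*[free enzyme]/(1 + ([starting material]/Km2) + ([target]/Kp2)) (0.120 M, 0.890 mM, k = 6.00 × 10⁶ /M/s, Ea = 13.0 kJ/mol)
    free enzyme → unfolded enzyme (k = 3.50 × 10⁻⁵ /s, Ea = 212 kJ/mol)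
    solid substrate ⇌ starting material, rate k4*(cs4 - [starting material]) while solid is left; crystals form when [starting material] > cs4 (solubility = 18.0 mM, k = 0.00110 /s)
    (constants at 37 °C)

Counted on this result, the flask's budget is 2690 target per free enzyme charged. A neighbour flask charged with 0.0025 mol% of free enzyme, the rest as in the flask, gets from the carried budget 3.44 plus −4.60 in powers of ten, which is 6.85%. That neighbour flask holds 6.90% at 40.0 min.

The runs come from a simulation for an exercise, and the scatter is random.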